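## Analysis of the target

The target is a lignan pentamer built on a furofuran of the (+)-syringaresinol type: a cis-fused 3,7-dioxabicyclo[3.3.0]octane in which C7 carries syringyl ring B, C7' carries syringyl ring C, and C8/C9 and C8'/C9' complete the two tetrahydrofuran rings. O4 of ring B is etherified by C8 of a guaiacylglycerol unit (chain A, ring A); O4 of ring C is etherified by C8 of a second unit (chain D, ring D), whose own O4 carries a third (chain E, ring E); rings A and E end in free phenols. There are ten stereocentres: the bicycle is 7S,8R,7'S,8'R (cis fusion, both aryl groups exo), chain A is 7R,8S (erythro), chain D is 7S,8S (threo) and chain E is 7S,8R (erythro). The three side-chain pairs are insulated from one another and from the core by aryl ether links, so each needs reagent control, and the two erythro ends have opposite absolute sense at C8. The sensitive elements are the five para-oxygenated benzylic C–O bonds (two cyclic ethers, three carbinols), which ionise in acid and can be cut by hydrogenolysis, the free phenols, and the β-aryl ether units, which suffer β-elimination or retro-aldol cleavage once a carbonyl sits next to C8. The synthesis is hard for three reasons: the two chemically identical syringyl rings must carry different substituents, the glycerol units have two different relative configurations, and three phenols must be addressed one at a time. The strategy rests on the chain C7–C8–C8'–C7' with its branches C9 and C9': C7 and C7' are benzylic and oxygenated, so C7' can enter as an acyl anion and C7 as an aldehyde carbon on the two alkene carbons of a butenolide whose carbonyl and acetal carbons are C9 and C9'.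

## Retrosynthetic reasoning

Final unmasking. Target 40 is traced to its hexasilyl ether 39, in which the two terminal phenols and four of the six alcohols are silylated. No skeletal bond is cut. The gain is an end-game of one buffered fluoride step, with no acid and no hydrogenolysis in the presence of five benzylic C–O bonds.

The erythro carbinols of chains A and E. The C7–H bonds of chains A and E in 39 are disconnected to diketone 38, and 38 to the threo alcohols 37. The dependable auxiliary aldol of an aryloxyacetyl imide is the syn one, and syn corresponds to threo in arylglycerol terms (erythro is 7R,8S or 7S,8R, the anti relationship). This is right for chain D but wrong for chains A and E. The two end units are therefore made threo and corrected at C7 through the ketone, where a chelate between the carbonyl and the α-aryloxy oxygen steers hydride to the erythro face. Both ends are corrected in the same three operations and C8 is never touched.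

C7–C8 of chains A and E. 37 comes from tetraol 36 by silylation of the primary hydroxyls, and 36 from bis-adduct 35 by reductive loss of the auxiliaries. 35 is cut at both C7–C8 bonds into bis-imide 31 and two molecules of aldehyde 33, which comes from vanillin 32. This is the one bond of a glycerol unit whose formation fixes C8 absolutely. C8 of chain A is S and C8 of chain E is R, so the imide on ring B carries one enantiomer of the auxiliary and the imide on ring D the other. The forward reaction has to enolise two imides in one molecule and add each to its own molecule of 33 under control of its own auxiliary.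

The aryl ether bonds and the order of the phenols. 31 is cut at the O–CH2 bond on ring B into phenol 30 and bromoacetyl imide 19. 30 comes from benzyl ether 29, which is cut at the O–CH2 bond on ring D into phenol 26 and the enantiomeric imide 28. 26 comes from allyl ether 25. Each ether oxygen is thus a phenol oxygen alkylated on a primary carbon, so the hindered phenols never have to displace at a secondary centre. The phenols of rings C, D and B are released in turn by three orthogonal events: fluoride, palladium-catalysed allyl transfer and hydrogenolysis. 19 and 28 come from oxazolidinones 18 and 27.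

Chain D. 25 is the bis-silyl ether of diol 24, which comes from syn adduct 23. 23 is cut at C7–C8 into imide 20 and aldehyde 21. Here the syn (threo) outcome is exactly the 7S,8S unit of the target, so no correction is needed. 20 is cut into phenol 17 and 19, and 17 comes from 16 by desilylation.

The bicycle. 16 is opened at C7–O and C7'–O to tetraol 15. Both carbons are benzylic and para-oxygenated, so they ionise under mild acid, and each cation can reach only the hydroxymethyl group of the other half in a five-membered closure. The configuration at C7 and C7' is therefore made in the closure (aryl anti to the neighbouring ring substituent), and 15 needs only C8 and C8' to be right. The forward reaction must be stopped at this kinetic product.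

Redox adjustment. 15 is the exhaustive hydride reduction product of keto lactone 14. The lactone carbonyl becomes C9, the acetal carbon becomes C9', the ketone becomes the C7' carbinol, and (−)-menthol 4 is released. 14 is the unmasked form of dithiane 13.

The key disconnection. 13 is cut at C7'–C8' and at C8–C7 into dithiane 9, butenolide 5 and aldehyde 10. The polarity of C7' is reversed in 9, so that it adds as a nucleophile to C4 of 5; the enolate so formed uses C3 to attack the carbonyl carbon of 10. One operation assembles the whole aryl–C4–aryl skeleton with the two rings already differentiated (silyl on ring C, benzyl on ring B). It also sets C8' from the acetal centre of 5 and C8 from C8'.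

Building blocks. 9 comes from aldehyde 7 and dithiol 8; 7 and 10 come from syringaldehyde 6. 5 comes from hydroxybutenolide 3 and 4 with crystallisation of the (5R) epimer, and 3 from furfural 1 via 2.

## Alternatives that were turned down

Alternative 1: The two terminal units are cut at their C7–aryl bonds, so rings A and E arrive last as nucleophiles. In the forward sense, two equivalents of the aryl titanium reagent A2 (tetravalent titanium) would add to the two α-aryloxy aldehyde groups of bis-aldehyde A1. A non-chelating metal should follow the Felkin–Anh course, with the aryloxy group anti to the incoming aryl, and give the anti (erythro) carbinols of A3. In its favour, both erythro centres are made directly in one convergent C–C bond-forming step. On this point it is stronger than the chosen route, which reaches the same relative configuration only through three extra operations (37 to 39). Against it, it is only an end-game: A1 already contains the furofuran, chain D and both C8 centres, none of which the disconnection explains. The two C8 centres have opposite configuration and would have to be attached to hindered phenols as secondary carbons. An α-aryloxy-β-silyloxy aldehyde is configurationally fragile (acidic α-hydrogen, β-elimination), and A1 has two of them. Selectivity would rest on substrate control alone. The chosen strategy solves the core, fixes each C8 by an auxiliary in the bond-forming event, and never isolates an α-aryloxy aldehyde.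

Alternative 2: Both C7–O and C7'–O bonds of the bicycle are disconnected with C7 and C7' at the methylene level, leading to the (2R,3R)-dibenzylbutanediol A4. Two equivalents of a high-potential quinone would abstract benzylic hydride first at C7 and then at C7', each cation being captured by the hydroxymethyl group of the other half, to give core A5, which is identical with 16. In its favour, A4 has only two stereocentres and no carbinol mixtures, and oxidation is applied only where the rings close. In step count to the core and in redox economy it is stronger than the chosen route, which spends steps 7 to 9 on unmasking, reduction and closure. Against it, the ether formed in the first closure has a benzylic, α-oxygenated C7–H that is a better hydride donor than the remaining C7' methylene, so over-oxidation competes with the second closure. A benzylic cation in a dibenzylbutane is also placed for Friedel–Crafts attack on the other electron-rich ring (six-membered aryltetralin), and the benzyl ether is itself a hydride donor. In its place the chosen strategy delivers C7 and C7' as alcohols directly from the C–C bond formation, so ring closure is a non-oxidative ionisation, and the risk sits in one conjugate addition–aldol event.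

Alternative 3: All four bonds to the carbonyl carbons are cut, so that C9 and C9' come from carbon monoxide A7 and the precursor is the E-configured (7S,7'S)-enediol A6. With a divalent palladium catalyst (Pd(OAc)2) and a quinone re-oxidant, one hydroxyl would form an alkoxycarbonyl palladium species that adds syn across the alkene. A second carbonylation captured by the other hydroxyl would give the cis-fused dilactone A8. In its favour, four bonds, two rings and both C8 centres arise in one step, and syn addition to an E-alkene must give the cis fusion. In bond economy it surpasses the chosen key step, which makes two bonds and no ring. Against it, A6 is a doubly benzylic, doubly allylic diol with electron-rich aryl groups, so ionisation, allylic transposition and cyclodehydration to a 2,5-diaryl furan are expected to outrun carbonylation. Insertion of an internal 1,2-disubstituted alkene is slow and invites β-hydride elimination. A6 also needs two controlled carbinol centres with two different aryl groups, and A8 still requires both lactone carbonyls to be reduced to methylene without opening the benzylic C–O bonds. The chosen strategy brings C9 and C9' in at oxidation levels that a single hydride reduction converts to the hydroxymethyl groups needed for closure, and it uses a reaction type with direct analogy.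

Key step: step 6

Remark on the chemistry (assumption): the carbinol centres formed at C7 in step 6 and at C7' in step 8 are taken on as epimer mixtures, because step 9 erases both; 13 and 14 are drawn as the (S)-carbinol and 15 with both carbinols undefined.

Stoichiometry: where one step takes up two molecules of the same component, the second molecule is entered under the reagents that add atoms, so that each equation balances as written.

Naming: "syringaresinol" means the (7S,8R,7'S,8'R) skeleton, (1S,3aR,4S,6aR)-1,4-bis(4-hydroxy-3,5-dimethoxyphenyl)tetrahydro-1H,3H-furo[3,4-c]furan, with O4 on ring B (at C7) and O4' on ring C (at C7'). Xc and Xc' are the enantiomeric 4-benzyl-2-oxooxazolidin-3-yl groups from 18 and 27, respectively. TBS is tert-butyldimethylsilyl and TIPS is triisopropylsilyl.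

## Route

Step 1
Reactants: 1 furfural
Product: 3 5-hydroxyfuran-2(5H)-one (racemic), via furfural endoperoxide 2 (not isolated)
Conditions: O2, hν (visible), methylene blue (cat.), MeOH, 15 °C
Reagents that add atoms: oxygen, O=O
Why: Dye-sensitised singlet oxygen adds across the furan diene in a [4+2] cycloaddition to give endoperoxide 2; methanol attacks the formyl group and fragmentation expels methyl formate, leaving the hydroxybutenolide (photo-oxygenation of furfural).

Step 2
Reactants: 3 5-hydroxyfuran-2(5H)-one; 4 (−)-menthol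
Product: 5 (5R)-5-[(1R,2S,5R)-menthyloxy]furan-2(5H)-one
Conditions: CSA (cat.), toluene, reflux (Dean–Stark); crystallisation from petroleum ether; mother liquor re-equilibrated with acid and recrystallised
Reagents that add atoms: none
Why: Acid-catalysed acetalisation of the pseudo-acid gives both C5 epimers, which interconvert under acid; the (5R) epimer crystallises, so crystallisation with re-equilibration of the mother liquor sets C5.

Step 3
Reactants: 6 syringaldehyde
Product: 7 3,5-dimethoxy-4-(triisopropylsilyloxy)benzaldehyde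
Conditions: TIPSCl, imidazole, DMAP (cat.), DMF, 40 °C
Reagents that add atoms: triisopropylsilyl chloride, CC(C)[Si](Cl)(C(C)C)C(C)C
Why: Imidazole-promoted silylation of the phenol; the bulky silyl ether is chosen to survive the organolithium base, LiAlH4 and mild acid and to be cleaved by fluoride while a benzyl ether stays.

Step 4
Reactants: 7 3,5-dimethoxy-4-(triisopropylsilyloxy)benzaldehyde; 8 propane-1,3-dithiol
Product: 9 2-[3,5-dimethoxy-4-(triisopropylsilyloxy)phenyl]-1,3-dithiane
Conditions: BF3·OEt2 (cat.), CH2Cl2, 0 °C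
Reagents that add atoms: none
Why: Lewis-acid-catalysed dithioacetalisation of an aryl aldehyde; the aryl silyl ether tolerates catalytic BF3·OEt2 at 0 °C.

Step 5
Reactants: 6 syringaldehyde
Product: 10 4-benzyloxy-3,5-dimethoxybenzaldehyde
Conditions: BnBr, K2CO3, DMF, rt
Reagents that add atoms: benzyl bromide, BrCc1ccccc1
Why: Williamson etherification of the phenoxide; benzyl is orthogonal to the silyl group on the other ring.

Step 6
Reactants: 9 2-[3,5-dimethoxy-4-(triisopropylsilyloxy)phenyl]-1,3-dithiane; 5 (5R)-5-menthyloxyfuran-2(5H)-one; 10 4-benzyloxy-3,5-dimethoxybenzaldehyde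
Product: 13 (3S,4R,5R)-3-[(S)-(4-benzyloxy-3,5-dimethoxyphenyl)(hydroxy)methyl]-4-{2-[3,5-dimethoxy-4-(triisopropylsilyloxy)phenyl]-1,3-dithian-2-yl}-5-[(1R,2S,5R)-menthyloxy]dihydrofuran-2(3H)-one, via 2-lithio-1,3-dithiane 11 (not isolated), via lactone lithium enolate 12 (not isolated)
Conditions: n-BuLi, THF, −78 → −30 °C; then 5, −78 °C; then 10, −78 °C; sat. aq. NH4Cl at −78 °C
Reagents that add atoms: none
Why: Deprotonation of 9 gives the sulfur-stabilised carbanion 11, an acyl-anion equivalent for C7' that adds 1,4 to butenolide 5 (bond C7'–C8'), and the lithium enolate 12 so formed is trapped in the same flask by aldehyde 10 in an aldol addition (bond C8–C7). The closest known reaction type is the tandem conjugate addition–electrophile trapping of lithiated 2-aryl-1,3-dithianes on 5-alkoxyfuran-2(5H)-ones. No ring is closed. C8' (lactone C4) is controlled by the menthyloxy acetal at C5, the nucleophile entering the flat enone on the face anti to the alkoxy group. C8 (lactone C3) is controlled by the new, very bulky C4 substituent, which sends the aldehyde to the opposite face of the enolate and gives the 3,4-trans-4,5-trans lactone that maps onto the 8R,8'R cis ring fusion. The carbinol C7 is governed only by the Zimmerman–Traxler preference of a cyclic lithium enolate and is expected to form with modest selectivity; it is drawn 7S, and a 7-epimer is carried along because step 9 erases this centre. The step needs 1,4- over 1,2-addition, which the soft, hindered dithiane anion and the acetal-bearing enone secure, and complete anti,anti selection in the ring, which the acetal centre secures; low temperature and a cold quench hold back retro-aldol cleavage and loss of menthoxide.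

Step 7
Reactants: 13 dithiane aldol lactone
Product: 14 (3S,4R,5R)-3-[(S)-(4-benzyloxy-3,5-dimethoxyphenyl)(hydroxy)methyl]-4-[3,5-dimethoxy-4-(triisopropylsilyloxy)benzoyl]-5-[(1R,2S,5R)-menthyloxy]dihydrofuran-2(3H)-one
Conditions: PhI(OCOCF3)2 (1.5 equiv), MeCN–H2O (9:1), 0 °C, short reaction time
Reagents that add atoms: water, O
Why: Oxidative dithioacetal hydrolysis by a trivalent iodine reagent: sulfur is activated, water adds and the ketone is released within minutes. The neutral to weakly acidic medium spares the acetal, the silyl ether and the base-sensitive β-alkoxy ketone.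

Step 8
Reactants: 14 keto lactone
Product: 15 (2R,3R)-2-[(4-benzyloxy-3,5-dimethoxyphenyl)(hydroxy)methyl]-3-{[3,5-dimethoxy-4-(triisopropylsilyloxy)phenyl](hydroxy)methyl}butane-1,4-diol (mixture at both carbinol carbons)
Conditions: LiAlH4 (excess), THF, −20 °C → rt, inverse addition
Reagents that add atoms: none
Why: Exhaustive hydride reduction: the lactone opens, the menthyl hemiacetal collapses to an aldehyde that is reduced in turn, and the aryl ketone gives the C7' carbinol. Adding 14 to excess hydride lets ketone reduction outrun enolisation, so C8 and C8' are kept.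

Step 9
Reactants: 15 tetraol
Product: 16 (7S,8R,7'S,8'R)-4-O-benzyl-4'-O-(triisopropylsilyl)syringaresinol
Conditions: CSA (0.1 equiv), CH2Cl2, 0 °C, short contact time; Et3N quench
Reagents that add atoms: none
Why: Acid-catalysed double dehydrative etherification: each para-oxygenated benzylic alcohol ionises to a planar, quinone-methide-like cation that is captured 5-exo-trig by the hydroxymethyl group of the other half (C7–O–C9' and C7'–O–C9), so the carbinol configurations of 15 are erased. Attack anti to the substituent on the adjacent ring carbon puts each aryl group exo (7S, 7'S on the 8R,8'R frame), the same preference as in the quinone methide closure by which this ring system arises in nature. The exo,exo isomer is only slightly favoured at equilibrium, hence weak acid, low temperature and a basic quench.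

Step 10
Reactants: 16 benzyl silyl furofuran
Product: 17 (7S,8R,7'S,8'R)-4-O-benzylsyringaresinol (ring C phenol free)
Conditions: TBAF, THF, 0 °C; aq. NH4Cl
Reagents that add atoms: none
Why: Fluoride cleavage of the aryl silyl ether; the benzyl ether and the bicycle are inert.

Step 11
Reactants: 18 4-benzyloxazolidin-2-one (whichever enantiomer gives the 2R,3S aldol centres in steps 13 and 22)
Product: 19 4-benzyl-3-(bromoacetyl)oxazolidin-2-one
Conditions: n-BuLi, THF, −78 °C; BrCH2COBr, −78 °C
Reagents that add atoms: bromoacetyl bromide, BrCC(Br)=O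
Why: N-acylation of the lithiated oxazolidinone; acyl substitution at the acid bromide is much faster than displacement of the α-bromide at −78 °C.

Step 12
Reactants: 17 ring C phenol; 19 bromoacetyl imide
Product: 20 4-O-benzyl-4'-O-[2-(4-benzyl-2-oxooxazolidin-3-yl)-2-oxoethyl]syringaresinol
Conditions: K2CO3, acetone, rt
Reagents that add atoms: none
Why: Williamson O-alkylation of the hindered phenoxide on a primary, carbonyl-activated bromide; weak base at room temperature spares the imide.

Step 13
Reactants: 20 ring C aryloxyacetyl imide; 21 4-(allyloxy)-3-methoxybenzaldehyde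
Product: 23 4-benzyl-3-[(2R,3S)-3-(4-allyloxy-3-methoxyphenyl)-3-hydroxy-2-(aryloxy)propanoyl]oxazolidin-2-one with aryloxy = O4' of 4-O-benzylsyringaresinol, via Z-boron enolate 22 (not isolated)
Conditions: Bu2BOTf, i-Pr2NEt, CH2Cl2, −78 → 0 °C; then 21, −78 → 0 °C; pH 7 buffer, MeOH, H2O2, 0 °C
Reagents that add atoms: none
Why: Evans syn aldol: soft enolisation gives the Z-boron enolate 22, which adds to 21 through a Zimmerman–Traxler chair with the auxiliary carbonyl turned away from the enolate oxygen, so that the benzyl group blocks one face. The auxiliary is taken in the series that makes the new centres 2R,3S, the syn arrangement that becomes threo-(7S,8S) of chain D once the auxiliary is removed.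

Step 14
Reactants: 23 syn aldol adduct
Product: 24 4-O-benzyl-4'-O-[(1S,2S)-1-(4-allyloxy-3-methoxyphenyl)-1,3-dihydroxypropan-2-yl]syringaresinol (chain D threo, 7S,8S)
Conditions: LiBH4, THF, H2O (1 equiv), 0 °C
Reagents that add atoms: none
Why: Reductive cleavage of the imide at the exocyclic carbonyl gives the primary alcohol and the recoverable auxiliary; no stereocentre is touched.

Step 15
Reactants: 24 threo diol
Product: 25 4-O-benzyl-4'-O-[(1S,2S)-1-(4-allyloxy-3-methoxyphenyl)-1,3-bis(tert-butyldimethylsilyloxy)propan-2-yl]syringaresinol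
Conditions: TBSCl, imidazole, DMAP (cat.), DMF, 40 °C
Reagents that add atoms: tert-butyldimethylsilyl chloride, CC(C)(C)[Si](C)(C)Cl
Why: Silylation of both hydroxyls; silyl chloride with imidazole is used instead of a silyl triflate to keep Lewis acid away from the benzylic ethers of the bicycle.

Step 16
Reactants: 25 ring D allyl ether
Product: 26 4-O-benzyl-4'-O-[(1S,2S)-1,3-bis(tert-butyldimethylsilyloxy)-1-(4-hydroxy-3-methoxyphenyl)propan-2-yl]syringaresinol (ring D phenol free)
Conditions: Pd(PPh3)4 (5 mol %), morpholine, THF, rt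
Reagents that add atoms: none
Why: Tsuji–Trost deallylation: zerovalent palladium ionises the aryl allyl ether to a π-allyl complex and phenoxide, and morpholine takes up the allyl group; benzyl and silyl ethers are inert.

Step 17
Reactants: 27 4-benzyloxazolidin-2-one (enantiomer giving the 2S,3R aldol centres in step 22)
Product: 28 4-benzyl-3-(bromoacetyl)oxazolidin-2-one (enantiomer of 19)
Conditions: n-BuLi, THF, −78 °C; BrCH2COBr, −78 °C
Reagents that add atoms: bromoacetyl bromide, BrCC(Br)=O
Why: N-acylation of the lithiated oxazolidinone, as in step 11.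

Step 18
Reactants: 26 ring D phenol; 28 bromoacetyl imide
Product: 29 4-O-benzyl-4'-O-[(1S,2S)-1-{4-[2-(4-benzyl-2-oxooxazolidin-3-yl)-2-oxoethoxy]-3-methoxyphenyl}-1,3-bis(tert-butyldimethylsilyloxy)propan-2-yl]syringaresinol
Conditions: K2CO3, acetone, rt
Reagents that add atoms: none
Why: Williamson O-alkylation as in step 12, here on the less hindered guaiacyl phenoxide; the auxiliary Xc' is placed where C8 of chain E must become R.

Step 19
Reactants: 29 ring D imide with benzyl ether on ring B
Product: 30 4'-O-[(1S,2S)-1-{4-[2-(4-benzyl-2-oxooxazolidin-3-yl)-2-oxoethoxy]-3-methoxyphenyl}-1,3-bis(tert-butyldimethylsilyloxy)propan-2-yl]syringaresinol (ring B phenol free)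
Conditions: H2 (1 atm), 10% Pd/C, EtOAc, rt, stopped after one equivalent
Reagents that add atoms: none
Why: Hydrogenolysis of the aryl benzyl ether is much faster than cleavage of the benzylic C–O bonds of the bicycle or of the benzylic silyl ether under neutral conditions; the C-benzyl group of the auxiliary and the imide are inert.

Step 20
Reactants: 30 ring B phenol; 19 bromoacetyl imide
Product: 31 4-O-[2-(4-benzyl-2-oxooxazolidin-3-yl)-2-oxoethyl] derivative of 30 (bis-imide: Xc on the ring B side, Xc' on the ring D side)
Conditions: K2CO3, acetone, rt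
Reagents that add atoms: none
Why: Williamson O-alkylation as in step 12; the imide already present is not deprotonated by K2CO3, and the auxiliary Xc is placed where C8 of chain A must become S.

Step 21
Reactants: 32 vanillin
Product: 33 3-methoxy-4-(triisopropylsilyloxy)benzaldehyde
Conditions: TIPSCl, imidazole, DMF, rt
Reagents that add atoms: triisopropylsilyl chloride, CC(C)[Si](Cl)(C(C)C)C(C)C
Why: Phenol silylation; the aryl silyl ether survives the boron aldol, LiBH4, the oxidation and Zn(BH4)2 and leaves with the other silyl groups in the last step.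

Step 22
Reactants: 31 bis-imide; 33 3-methoxy-4-(triisopropylsilyloxy)benzaldehyde (two molecules are taken up, one at each imide)
Product: 35 bis syn-aldol adduct: ring B side (2R,3S)-3-hydroxy-3-[3-methoxy-4-(triisopropylsilyloxy)phenyl]-2-aryloxypropanoyl-Xc and ring D side (2S,3R)-3-hydroxy-3-[3-methoxy-4-(triisopropylsilyloxy)phenyl]-2-aryloxypropanoyl-Xc', via bis(boron enolate) 34 (not isolated)
Conditions: Bu2BOTf (2.4 equiv), i-Pr2NEt (3 equiv), CH2Cl2, −78 → 0 °C; then 33 (3 equiv in all), −78 → 0 °C; pH 7 buffer, MeOH, H2O2, 0 °C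
Reagents that add atoms: 3-methoxy-4-(triisopropylsilyloxy)benzaldehyde (second molar equivalent of 33), COc1cc(C=O)ccc1O[Si](C(C)C)(C(C)C)C(C)C
Why: Twofold Evans syn aldol through Z-boron enolates and Zimmerman–Traxler chairs, each enolate taking up one molecule of 33; the two sites are remote, so each auxiliary controls its own pair of centres. Xc is defined as the enantiomer that gives the precursor of chain A with 7S,8S and Xc' as the one giving that of chain E with 7R,8R, so both C8 centres already have the configuration of the target.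

Step 23
Reactants: 35 bis syn-aldol adduct
Product: 36 tetraol with chain A threo (7S,8S) and chain E threo (7R,8R); chain D bis-O-TBS, rings A and E O-TIPS
Conditions: LiBH4, THF, H2O (2 equiv), 0 °C
Reagents that add atoms: none
Why: Twofold reductive removal of the auxiliaries as in step 14; both oxazolidinones are recovered.

Step 24
Reactants: 36 bis-threo tetraol
Product: 37 9-O-TBS ethers of chains A and E of 36 (both C7 hydroxyls free)
Conditions: TBSCl (2.2 equiv), imidazole, CH2Cl2, 0 °C
Reagents that add atoms: tert-butyldimethylsilyl chloride, CC(C)(C)[Si](C)(C)Cl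
Why: Selective silylation of the two primary hydroxyls over the hindered secondary benzylic ones; this masks C9–OH with a poorly coordinating group before oxidation and chelation-controlled reduction.

Step 25
Reactants: 37 bis-threo diol
Product: 38 7-oxo derivative of chains A and E (diketone; C8 of chain A is S, C8 of chain E is R)
Conditions: Dess–Martin periodinane, NaHCO3, CH2Cl2, 0 °C → rt
Reagents that add atoms: none
Why: Dess–Martin oxidation of the two secondary benzylic alcohols under buffered, non-basic conditions, so that the α-aryloxy centres are not enolised and the β-silyloxy groups are not eliminated; 38 is used at once.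

Step 26
Reactants: 38 diketone
Product: 39 hexasilyl ether of the target: chain A erythro (7R,8S), chain D threo (7S,8S), chain E erythro (7S,8R); 9-O-TBS on chains A, D and E, 7-O-TBS on chain D, O-TIPS on rings A and E
Conditions: Zn(BH4)2, Et2O–CH2Cl2, −40 → −20 °C
Reagents that add atoms: none
Why: Chelation-controlled (Cram-chelate) ketone reduction: zinc ties the carbonyl oxygen to the α-aryloxy oxygen, helped by the ortho-methoxy groups, and hydride enters the five-membered chelate from the side of the C8 hydrogen, away from CH2OTBS. This gives the anti (erythro) carbinols, 7R next to 8S in chain A and 7S next to 8R in chain E; the silyloxy group at C9 is too hindered to compete as a ligand.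

Step 27
Reactants: 39 hexasilyl ether
Product: 40 target, (7S,8R,7'S,8'R)-syringaresinol 4-O-[erythro-(7R,8S)-guaiacylglycerol-8-yl] 4'-O-{threo-(7S,8S)-4-O-[erythro-(7S,8R)-guaiacylglycerol-8-yl]guaiacylglycerol-8-yl} diether
Conditions: TBAF, AcOH, THF, 0 °C → rt
Reagents that add atoms: none
Why: Fluoride removes all six silyl groups (four alkyl TBS, two aryl TIPS) in one operation; buffering with acetic acid keeps the liberated phenoxides from base-induced side reactions of the para-hydroxybenzylic carbinols.

## Compound list

1 | furfural (furan-2-carbaldehyde) | O=Cc1ccco1 | starting material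
2 | furfural 2,5-endoperoxide, 2,3,7-trioxabicyclo[2.2.1]hept-5-ene-1-carbaldehyde | O=CC12OOC(C=C1)O2 | intermediate (not isolated)
3 | 5-hydroxyfuran-2(5H)-one (racemic) | O=C1C=CC(O)O1 | intermediate
4 | (−)-menthol, (1R,2S,5R)-2-isopropyl-5-methylcyclohexan-1-ol | CC(C)[C@@H]1CC[C@@H](C)C[C@H]1O | starting material
5 | (5R)-5-[(1R,2S,5R)-menthyloxy]furan-2(5H)-one | O=C1O[C@@H](O[C@@H]2C[C@H](C)CC[C@H]2C(C)C)C=C1 | intermediate
6 | syringaldehyde | COc1cc(C=O)cc(OC)c1O | starting material
7 | 3,5-dimethoxy-4-(triisopropylsilyloxy)benzaldehyde | COc1cc(C=O)cc(OC)c1O[Si](C(C)C)(C(C)C)C(C)C | intermediate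
8 | propane-1,3-dithiol | SCCCS | starting material
9 | 2-[3,5-dimethoxy-4-(triisopropylsilyloxy)phenyl]-1,3-dithiane | C1CSC(SC1)c1cc(OC)c(O[Si](C(C)C)(C(C)C)C(C)C)c(OC)c1 | intermediate
10 | 4-benzyloxy-3,5-dimethoxybenzaldehyde | COc1cc(C=O)cc(OC)c1OCc1ccccc1 | intermediate
11 | 2-lithio-2-[3,5-dimethoxy-4-(triisopropylsilyloxy)phenyl]-1,3-dithiane | [Li]C1(SCCCS1)c1cc(OC)c(O[Si](C(C)C)(C(C)C)C(C)C)c(OC)c1 | intermediate (not isolated)
12 | lithium (4R,5R)-4-{2-[3,5-dimethoxy-4-(triisopropylsilyloxy)phenyl]-1,3-dithian-2-yl}-5-[(1R,2S,5R)-menthyloxy]-4,5-dihydrofuran-2-olate | [Li]OC1=C[C@@H](C2(SCCCS2)c2cc(OC)c(O[Si](C(C)C)(C(C)C)C(C)C)c(OC)c2)[C@H](O[C@@H]2C[C@H](C)CC[C@H]2C(C)C)O1 | intermediate (not isolated)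
13 | (3S,4R,5R)-3-[(S)-(4-benzyloxy-3,5-dimethoxyphenyl)(hydroxy)methyl]-4-{2-[3,5-dimethoxy-4-(triisopropylsilyloxy)phenyl]-1,3-dithian-2-yl}-5-[(1R,2S,5R)-menthyloxy]dihydrofuran-2(3H)-one (a carbinol epimer may accompany it) | O=C1O[C@@H](O[C@@H]2C[C@H](C)CC[C@H]2C(C)C)[C@H](C2(SCCCS2)c2cc(OC)c(O[Si](C(C)C)(C(C)C)C(C)C)c(OC)c2)[C@H]1[C@H](O)c1cc(OC)c(OCc2ccccc2)c(OC)c1 | intermediate
14 | (3S,4R,5R)-3-[(S)-(4-benzyloxy-3,5-dimethoxyphenyl)(hydroxy)methyl]-4-[3,5-dimethoxy-4-(triisopropylsilyloxy)benzoyl]-5-[(1R,2S,5R)-menthyloxy]dihydrofuran-2(3H)-one | O=C1O[C@@H](O[C@@H]2C[C@H](C)CC[C@H]2C(C)C)[C@H](C(=O)c2cc(OC)c(O[Si](C(C)C)(C(C)C)C(C)C)c(OC)c2)[C@H]1[C@H](O)c1cc(OC)c(OCc2ccccc2)c(OC)c1 | intermediate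
15 | (2R,3R)-2-[(4-benzyloxy-3,5-dimethoxyphenyl)(hydroxy)methyl]-3-{[3,5-dimethoxy-4-(triisopropylsilyloxy)phenyl](hydroxy)methyl}butane-1,4-diol, mixture at both carbinol carbons | COc1cc(cc(OC)c1OCc1ccccc1)C(O)[C@@H](CO)[C@H](CO)C(O)c1cc(OC)c(O[Si](C(C)C)(C(C)C)C(C)C)c(OC)c1 | intermediate
16 | (7S,8R,7'S,8'R)-4-O-benzyl-4'-O-(triisopropylsilyl)syringaresinol, (1S,3aR,4S,6aR)-1-(4-benzyloxy-3,5-dimethoxyphenyl)-4-[3,5-dimethoxy-4-(triisopropylsilyloxy)phenyl]tetrahydro-1H,3H-furo[3,4-c]furan | COc1cc(cc(OC)c1OCc1ccccc1)[C@H]1OC[C@H]2[C@@H]1CO[C@@H]2c1cc(OC)c(O[Si](C(C)C)(C(C)C)C(C)C)c(OC)c1 | intermediate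
17 | (7S,8R,7'S,8'R)-4-O-benzylsyringaresinol (ring C phenol free) | COc1cc(cc(OC)c1OCc1ccccc1)[C@H]1OC[C@H]2[C@@H]1CO[C@@H]2c1cc(OC)c(O)c(OC)c1 | intermediate
18 | 4-benzyloxazolidin-2-one (one enantiomer; hand of the auxiliary not drawn in 18, 27 or their derivatives) | O=C1NC(Cc2ccccc2)CO1 | starting material
19 | 4-benzyl-3-(bromoacetyl)oxazolidin-2-one | BrCC(=O)N1C(Cc2ccccc2)COC1=O | intermediate
20 | 4-O-benzyl-4'-O-[2-(4-benzyl-2-oxooxazolidin-3-yl)-2-oxoethyl]syringaresinol | COc1cc(cc(OC)c1OCc1ccccc1)[C@H]1OC[C@H]2[C@@H]1CO[C@@H]2c1cc(OC)c(OCC(=O)N2C(Cc3ccccc3)COC2=O)c(OC)c1 | intermediate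
21 | 4-(allyloxy)-3-methoxybenzaldehyde | C=CCOc1ccc(C=O)cc1OC | starting material
22 | Z-dibutylboron enolate of 20 (aryloxy and OBBu2 cis) | COc1cc(cc(OC)c1OCc1ccccc1)[C@H]1OC[C@H]2[C@@H]1CO[C@@H]2c1cc(OC)c(O/C=C(\OB(CCCC)CCCC)N2C(Cc3ccccc3)COC2=O)c(OC)c1 | intermediate (not isolated)
23 | 4-benzyl-3-[(2R,3S)-3-(4-allyloxy-3-methoxyphenyl)-3-hydroxy-2-(aryloxy)propanoyl]oxazolidin-2-one, aryloxy = O4' of 4-O-benzylsyringaresinol | COc1cc(cc(OC)c1OCc1ccccc1)[C@H]1OC[C@H]2[C@@H]1CO[C@@H]2c1cc(OC)c(O[C@@H](C(=O)N2C(Cc3ccccc3)COC2=O)[C@@H](O)c2ccc(OCC=C)c(OC)c2)c(OC)c1 | intermediate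
24 | 4-O-benzyl-4'-O-[(1S,2S)-1-(4-allyloxy-3-methoxyphenyl)-1,3-dihydroxypropan-2-yl]syringaresinol (chain D threo, 7S,8S) | COc1cc(cc(OC)c1OCc1ccccc1)[C@H]1OC[C@H]2[C@@H]1CO[C@@H]2c1cc(OC)c(O[C@@H](CO)[C@@H](O)c2ccc(OCC=C)c(OC)c2)c(OC)c1 | intermediate
25 | 4-O-benzyl-4'-O-[(1S,2S)-1-(4-allyloxy-3-methoxyphenyl)-1,3-bis(tert-butyldimethylsilyloxy)propan-2-yl]syringaresinol | COc1cc(cc(OC)c1OCc1ccccc1)[C@H]1OC[C@H]2[C@@H]1CO[C@@H]2c1cc(OC)c(O[C@@H](CO[Si](C)(C)C(C)(C)C)[C@@H](O[Si](C)(C)C(C)(C)C)c2ccc(OCC=C)c(OC)c2)c(OC)c1 | intermediate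
26 | 4-O-benzyl-4'-O-[(1S,2S)-1,3-bis(tert-butyldimethylsilyloxy)-1-(4-hydroxy-3-methoxyphenyl)propan-2-yl]syringaresinol (ring D phenol free) | COc1cc(cc(OC)c1OCc1ccccc1)[C@H]1OC[C@H]2[C@@H]1CO[C@@H]2c1cc(OC)c(O[C@@H](CO[Si](C)(C)C(C)(C)C)[C@@H](O[Si](C)(C)C(C)(C)C)c2ccc(O)c(OC)c2)c(OC)c1 | intermediate
27 | 4-benzyloxazolidin-2-one (enantiomer of 18) | O=C1NC(Cc2ccccc2)CO1 | starting material
28 | 4-benzyl-3-(bromoacetyl)oxazolidin-2-one (enantiomer of 19) | BrCC(=O)N1C(Cc2ccccc2)COC1=O | intermediate
29 | 4-O-benzyl-4'-O-[(1S,2S)-1-{4-[2-(4-benzyl-2-oxooxazolidin-3-yl)-2-oxoethoxy]-3-methoxyphenyl}-1,3-bis(tert-butyldimethylsilyloxy)propan-2-yl]syringaresinol | COc1cc(cc(OC)c1OCc1ccccc1)[C@H]1OC[C@H]2[C@@H]1CO[C@@H]2c1cc(OC)c(O[C@@H](CO[Si](C)(C)C(C)(C)C)[C@@H](O[Si](C)(C)C(C)(C)C)c2ccc(OCC(=O)N3C(Cc4ccccc4)COC3=O)c(OC)c2)c(OC)c1 | intermediate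
30 | 4'-O-[(1S,2S)-1-{4-[2-(4-benzyl-2-oxooxazolidin-3-yl)-2-oxoethoxy]-3-methoxyphenyl}-1,3-bis(tert-butyldimethylsilyloxy)propan-2-yl]syringaresinol (ring B phenol free) | COc1cc(cc(OC)c1O)[C@H]1OC[C@H]2[C@@H]1CO[C@@H]2c1cc(OC)c(O[C@@H](CO[Si](C)(C)C(C)(C)C)[C@@H](O[Si](C)(C)C(C)(C)C)c2ccc(OCC(=O)N3C(Cc4ccccc4)COC3=O)c(OC)c2)c(OC)c1 | intermediate
31 | bis-imide: 30 carrying CH2C(=O)Xc on O4 of ring B, with CH2C(=O)Xc' on O4 of ring D | O=C(COc1c(OC)cc(cc1OC)[C@H]1OC[C@H]2[C@@H]1CO[C@@H]2c1cc(OC)c(O[C@@H](CO[Si](C)(C)C(C)(C)C)[C@@H](O[Si](C)(C)C(C)(C)C)c2ccc(OCC(=O)N3C(Cc4ccccc4)COC3=O)c(OC)c2)c(OC)c1)N1C(Cc2ccccc2)COC1=O | intermediate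
32 | vanillin | COc1cc(C=O)ccc1O | starting material
33 | 3-methoxy-4-(triisopropylsilyloxy)benzaldehyde | COc1cc(C=O)ccc1O[Si](C(C)C)(C(C)C)C(C)C | intermediate
34 | bis(Z-dibutylboron enolate) of 31 | CCCCB(CCCC)O/C(=C\Oc1c(OC)cc(cc1OC)[C@H]1OC[C@H]2[C@@H]1CO[C@@H]2c1cc(OC)c(O[C@@H](CO[Si](C)(C)C(C)(C)C)[C@@H](O[Si](C)(C)C(C)(C)C)c2ccc(O/C=C(\OB(CCCC)CCCC)N3C(Cc4ccccc4)COC3=O)c(OC)c2)c(OC)c1)N1C(Cc2ccccc2)COC1=O | intermediate (not isolated)
35 | bis syn-aldol adduct: (2R,3S)-3-hydroxy-3-[3-methoxy-4-(triisopropylsilyloxy)phenyl]propanoyl-Xc on O4 of ring B and the (2S,3R)-analogue with Xc' on O4 of ring D; chain D (7S,8S) bis-O-TBS | CC(C)[Si](C(C)C)(C(C)C)Oc1ccc(cc1OC)[C@H](O)[C@H](C(=O)N1C(Cc2ccccc2)COC1=O)Oc1c(OC)cc(cc1OC)[C@H]1OC[C@H]2[C@@H]1CO[C@@H]2c1cc(OC)c(O[C@@H](CO[Si](C)(C)C(C)(C)C)[C@@H](O[Si](C)(C)C(C)(C)C)c2ccc(O[C@H](C(=O)N3C(Cc4ccccc4)COC3=O)[C@H](O)c3ccc(O[Si](C(C)C)(C(C)C)C(C)C)c(OC)c3)c(OC)c2)c(OC)c1 | intermediate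
36 | tetraol: chain A threo (7S,8S) and chain E threo (7R,8R) with free 7- and 9-hydroxyls; chain D (7S,8S) bis-O-TBS; rings A and E O-TIPS | CC(C)[Si](C(C)C)(C(C)C)Oc1ccc(cc1OC)[C@H](O)[C@H](CO)Oc1c(OC)cc(cc1OC)[C@H]1OC[C@H]2[C@@H]1CO[C@@H]2c1cc(OC)c(O[C@@H](CO[Si](C)(C)C(C)(C)C)[C@@H](O[Si](C)(C)C(C)(C)C)c2ccc(O[C@H](CO)[C@H](O)c3ccc(O[Si](C(C)C)(C(C)C)C(C)C)c(OC)c3)c(OC)c2)c(OC)c1 | intermediate
37 | 36 with 9-O-TBS on chains A and E (7-hydroxyls of chains A and E free) | CC(C)[Si](C(C)C)(C(C)C)Oc1ccc(cc1OC)[C@H](O)[C@H](CO[Si](C)(C)C(C)(C)C)Oc1c(OC)cc(cc1OC)[C@H]1OC[C@H]2[C@@H]1CO[C@@H]2c1cc(OC)c(O[C@@H](CO[Si](C)(C)C(C)(C)C)[C@@H](O[Si](C)(C)C(C)(C)C)c2ccc(O[C@H](CO[Si](C)(C)C(C)(C)C)[C@H](O)c3ccc(O[Si](C(C)C)(C(C)C)C(C)C)c(OC)c3)c(OC)c2)c(OC)c1 | intermediate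
38 | diketone: 7-oxo in chains A (8S) and E (8R), otherwise as 37 | CC(C)[Si](C(C)C)(C(C)C)Oc1ccc(cc1OC)C(=O)[C@H](CO[Si](C)(C)C(C)(C)C)Oc1c(OC)cc(cc1OC)[C@H]1OC[C@H]2[C@@H]1CO[C@@H]2c1cc(OC)c(O[C@@H](CO[Si](C)(C)C(C)(C)C)[C@@H](O[Si](C)(C)C(C)(C)C)c2ccc(O[C@H](CO[Si](C)(C)C(C)(C)C)C(=O)c3ccc(O[Si](C(C)C)(C(C)C)C(C)C)c(OC)c3)c(OC)c2)c(OC)c1 | intermediate
39 | hexasilyl ether of the target: chain A erythro (7R,8S), chain D threo (7S,8S), chain E erythro (7S,8R); 9-O-TBS on chains A, D, E; 7-O-TBS on chain D; O-TIPS on rings A and E | CC(C)[Si](C(C)C)(C(C)C)Oc1ccc(cc1OC)[C@@H](O)[C@H](CO[Si](C)(C)C(C)(C)C)Oc1c(OC)cc(cc1OC)[C@H]1OC[C@H]2[C@@H]1CO[C@@H]2c1cc(OC)c(O[C@@H](CO[Si](C)(C)C(C)(C)C)[C@@H](O[Si](C)(C)C(C)(C)C)c2ccc(O[C@H](CO[Si](C)(C)C(C)(C)C)[C@@H](O)c3ccc(O[Si](C(C)C)(C(C)C)C(C)C)c(OC)c3)c(OC)c2)c(OC)c1 | intermediate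
40 | CNP0316493.3: (7S,8R,7'S,8'R)-syringaresinol 4-O-[erythro-(7R,8S)-guaiacylglycerol-8-yl] 4'-O-{threo-(7S,8S)-4-O-[erythro-(7S,8R)-guaiacylglycerol-8-yl]guaiacylglycerol-8-yl} diether | COc1cc([C@@H](O)[C@H](CO)Oc2c(OC)cc([C@H]3OC[C@H]4[C@@H]3CO[C@@H]4c3cc(OC)c(O[C@@H](CO)[C@@H](O)c4ccc(O[C@H](CO)[C@@H](O)c5ccc(O)c(OC)c5)c(OC)c4)c(OC)c3)cc2OC)ccc1O | target

## Step count and risk

Total step count: 27. Longest linear sequence: 21 steps (steps 1, 2, 6–10, 12–16, 18–20 and 22–27, from furfural 1 to 40; the line from syringaldehyde 6 through steps 3 and 4 is equally long).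

Steps least certain to work

Step 6 (key step). The bulky group at C4 of enolate 12 may slow the aldol trapping. Proton transfer to the enolate, retro-aldol cleavage of the lithium aldolate on warming, or loss of menthoxide from the β-alkoxy lactone can then compete. Direct 1,2-addition of the dithiane anion to the lactone carbonyl is a further leak. Low selectivity at the carbinol is tolerated. Fallback: it sets out from 9 and 5 and comes back at 13. The conjugate addition is run alone and quenched with NH4Cl to give the Michael adduct lactone F1. F1 is deprotonated with LiN(i-Pr)2 at −78 °C, the enolate is transmetalated with ZnCl2 and then treated with 10. The zinc aldolate is much less prone to retro-aldol cleavage, and the C4 substituent again directs the aldehyde to the trans face, giving 13.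

Step 9. Under acid, the benzylic ether bonds of 16 can re-ionise once they have formed, so the product drifts towards its 7- or 7'-epimers; the exo,exo isomer is a kinetic product, not a strongly favoured equilibrium one. The benzylic cation can also be captured by the other electron-rich ring (Friedel–Crafts closure to an aryltetralin) or by the other benzylic hydroxyl. Fallback: it sets out from 15 and comes back at 16. The closure is driven by sulfonylation in a basic medium (MsCl, Et3N, CH2Cl2, −20 → 0 °C). The benzylic sulfonates of these electron-rich carbinols ionise without any protic acid and are captured by the hydroxymethyl groups, and the closed ethers cannot re-ionise in the presence of amine. Any endo-aryl isomer that arises because a primary sulfonate forms first and is displaced by a benzylic hydroxyl with retention at the carbinol is removed by chromatography. No new compound is isolated.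

Step 13 (the same concern holds for step 22). The 2,6-dimethoxyphenoxy group next to the enolate carbon is large and electron-withdrawing. Enolisation may be incomplete or the boron enolate sluggish toward an electron-rich aldehyde, which would show as low conversion or eroded syn selectivity. In step 22 one of the two sites may fail to react. Fallback: it sets out from 17 and comes back at 24. Phenol 17 is alkylated (K2CO3, acetone) with the bromoacetyl thiazolidinethione F2, made from commercial (R)-4-benzyl-1,3-thiazolidine-2-thione and bromoacetyl bromide, to give the N-(aryloxyacetyl)thiazolidinethione F3. Its chlorotitanium enolate (TiCl4, i-Pr2NEt, N-methylpyrrolidinone, CH2Cl2, −78 → 0 °C) is more nucleophilic than the boron enolate and adds to 21 in the syn sense to give adduct F4. NaBH4 in THF–EtOH removes the auxiliary and returns diol 24.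

Step 26. The facial selectivity of the double reduction may be poor if zinc does not hold the α-aryloxy oxygen firmly; a Felkin–Anh course would return the threo carbinols. The α-centres of 38 may also epimerise, or silanolate may be eliminated, before reduction. Fallback: it sets out from 37 and comes back at 39, avoiding the ketone altogether. Both threo carbinols are inverted by a Mitsunobu reaction (4-nitrobenzoic acid, PPh3, DIAD, toluene, 0 °C) to the bis(4-nitrobenzoate) F5, which has the erythro configuration at both ends. Methanolysis (K2CO3, MeOH, 0 °C) then gives 39. Should aryl silyl ethers be partly lost in the methanolysis, the material still converges on 40 in step 27.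

## Further compounds

F1 | step 6 | (4R,5R)-4-{2-[3,5-dimethoxy-4-(triisopropylsilyloxy)phenyl]-1,3-dithian-2-yl}-5-[(1R,2S,5R)-menthyloxy]dihydrofuran-2(3H)-one | O=C1O[C@@H](O[C@@H]2C[C@H](C)CC[C@H]2C(C)C)[C@H](C2(SCCCS2)c2cc(OC)c(O[Si](C(C)C)(C(C)C)C(C)C)c(OC)c2)C1
F0 | step 9 | none | none
F2 | step 13 | (R)-4-benzyl-3-(bromoacetyl)-1,3-thiazolidine-2-thione | BrCC(=O)N1[C@H](Cc2ccccc2)CSC1=S
F3 | step 13 | 4-O-benzyl-4'-O-{2-[(R)-4-benzyl-2-thioxo-1,3-thiazolidin-3-yl]-2-oxoethyl}syringaresinol | COc1cc(cc(OC)c1OCc1ccccc1)[C@H]1OC[C@H]2[C@@H]1CO[C@@H]2c1cc(OC)c(OCC(=O)N2[C@H](Cc3ccccc3)CSC2=S)c(OC)c1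
F4 | step 13 | (2R,3S)-3-(4-allyloxy-3-methoxyphenyl)-3-hydroxy-2-(aryloxy)propanoyl derivative of (R)-4-benzyl-1,3-thiazolidine-2-thione, aryloxy = O4' of 4-O-benzylsyringaresinol | COc1cc(cc(OC)c1OCc1ccccc1)[C@H]1OC[C@H]2[C@@H]1CO[C@@H]2c1cc(OC)c(O[C@@H](C(=O)N2[C@H](Cc3ccccc3)CSC2=S)[C@@H](O)c2ccc(OCC=C)c(OC)c2)c(OC)c1
F5 | step 26 | 7-O-(4-nitrobenzoyl) esters of 39 in chains A (7R,8S) and E (7S,8R) | CC(C)[Si](C(C)C)(C(C)C)Oc1ccc(cc1OC)[C@@H](OC(=O)c1ccc(cc1)[N+](=O)[O-])[C@H](CO[Si](C)(C)C(C)(C)C)Oc1c(OC)cc(cc1OC)[C@H]1OC[C@H]2[C@@H]1CO[C@@H]2c1cc(OC)c(O[C@@H](CO[Si](C)(C)C(C)(C)C)[C@@H](O[Si](C)(C)C(C)(C)C)c2ccc(O[C@H](CO[Si](C)(C)C(C)(C)C)[C@@H](OC(=O)c3ccc(cc3)[N+](=O)[O-])c3ccc(O[Si](C(C)C)(C(C)C)C(C)C)c(OC)c3)c(OC)c2)c(OC)c1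
A1 | alternative 1 | bis-aldehyde: protected core with chain D (7S,8S) bis-O-TBS, carrying (S)-1-formyl-2-(TBS-oxy)ethyl on O4 of ring B and (R)-1-formyl-2-(TBS-oxy)ethyl on O4 of ring D | O=C[C@H](CO[Si](C)(C)C(C)(C)C)Oc1c(OC)cc(cc1OC)[C@H]1OC[C@H]2[C@@H]1CO[C@@H]2c1cc(OC)c(O[C@@H](CO[Si](C)(C)C(C)(C)C)[C@@H](O[Si](C)(C)C(C)(C)C)c2ccc(O[C@H](CO[Si](C)(C)C(C)(C)C)C=O)c(OC)c2)c(OC)c1
A2 | alternative 1 | (4-benzyloxy-3-methoxyphenyl)titanium triisopropoxide | COc1cc([Ti](OC(C)C)(OC(C)C)OC(C)C)ccc1OCc1ccccc1
A3 | alternative 1 | protected target with free C7 hydroxyls in chains A and E, O-benzyl on rings A and E, TBS on the other four alcohols | COc1cc([C@@H](O)[C@H](CO[Si](C)(C)C(C)(C)C)Oc2c(OC)cc([C@H]3OC[C@H]4[C@@H]3CO[C@@H]4c3cc(OC)c(O[C@@H](CO[Si](C)(C)C(C)(C)C)[C@@H](O[Si](C)(C)C(C)(C)C)c4ccc(O[C@H](CO[Si](C)(C)C(C)(C)C)[C@@H](O)c5ccc(OCc6ccccc6)c(OC)c5)c(OC)c4)c(OC)c3)cc2OC)ccc1OCc1ccccc1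
A4 | alternative 2 | (2R,3R)-2-(4-benzyloxy-3,5-dimethoxybenzyl)-3-[3,5-dimethoxy-4-(triisopropylsilyloxy)benzyl]butane-1,4-diol | COc1cc(cc(OC)c1OCc1ccccc1)C[C@@H](CO)[C@H](CO)Cc1cc(OC)c(O[Si](C(C)C)(C(C)C)C(C)C)c(OC)c1
A5 | alternative 2 | (7S,8R,7'S,8'R)-4-O-benzyl-4'-O-(triisopropylsilyl)syringaresinol, identical with 16 | COc1cc(cc(OC)c1OCc1ccccc1)[C@H]1OC[C@H]2[C@@H]1CO[C@@H]2c1cc(OC)c(O[Si](C(C)C)(C(C)C)C(C)C)c(OC)c1
A6 | alternative 3 | (1S,4S,2E)-1-(4-benzyloxy-3,5-dimethoxyphenyl)-4-[3,5-dimethoxy-4-(triisopropylsilyloxy)phenyl]but-2-ene-1,4-diol | COc1cc(cc(OC)c1OCc1ccccc1)[C@@H](O)/C=C/[C@H](O)c1cc(OC)c(O[Si](C(C)C)(C(C)C)C(C)C)c(OC)c1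
A7 | alternative 3 | carbon monoxide | [C-]#[O+]
A8 | alternative 3 | cis-fused 2,6-diaryl-3,7-dioxabicyclo[3.3.0]octane-4,8-dione with both aryl groups exo (C7, C7', C8, C8' arranged as in the target), ring B O-benzyl, ring C O-TIPS | COc1cc(cc(OC)c1OCc1ccccc1)[C@H]1OC(=O)[C@H]2[C@@H]1C(=O)O[C@@H]2c1cc(OC)c(O[Si](C(C)C)(C(C)C)C(C)C)c(OC)c1
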